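Reciprocal hours are the unit to carry across this bench. In the south run, 0.173 M of target stands over 0.075 M of reagent charged, so target forms without using reagent up, and a clock can be read for it.

| flask | starting material | reagent | temperature | remark | time |
|---|---|---|---|---|---|
| north-west | 0.066 M | 0.075 M | 65 °C | run made earlier |  |
| south | 0.23 M | 0.075 M | 98 °C | run made earlier |  |
| south-east | 0.050 M | 0.045 M | 65 °C | run made earlier |  |
| noon | 0.20 M | 0.120 M | 50 °C |  | 2.0 h |
| midnight | 0.10 M | 0.0250 M | 110 °C |  | 2.0 h |
| spring | 0.15 M | 0.0750 M | 60 °C |  | 2.0 h |
| dusk | 0.050 M | 0.0400 M | 90 °C |  | 2.0 h |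
| summer | 0.050 M | 0.0750 M | 90 °C |  | 2.0 h |

| north-west: time / h | north-west: target / % | south: time / min | south: target / % | south-east: time / h | south-east: target / % |
|---|---|---|---|---|---|
| 0.333 | 11 | 6.00 | 60 | 0.333 | 9 |
| 0.667 | 13 | 12.0 | 69 | 0.667 | 14 |
| 1.33 | 19 | 25.0 | 74 | 1.33 | 20 |
| 2.50 | 22 | 40.0 | 73 | 2.50 | 28 |
| 5.00 | 25 | 80.0 | 75 | 5.00 | 33 |

(readings scatter by 1.5 percentage points)

- amounts and yields of target count crystals too
- given per volume of solution although it is solid: crystals
- reactions considered so far: starting material + reagent -> intermediate B; starting material + reagent -> intermediate A; intermediate B <-> intermediate A; reagent + intermediate B -> side product; starting material -> target; crystals <-> target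

- all flasks from highest to lowest amount of target, in percent of the starting material charged, at 2.0 h (noon / midnight / spring / dusk / summer)
- the amount of target, in percent of the starting material charged of the flask you put first, at 2.0 h
- the amount of target, in percent of the starting material charged of the flask you put last, at 2.0 h

For whoever takes over: each flask holds starting material and reagent, and the starting material has a first-order road to target. The first readings at 65 °C give that constant, and the south run's rise towards its plateau gives it at 98 °C:

k = 0.316 h⁻¹ and 16.1 h⁻¹, doubling every 5.82 K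

Reagent takes a toll. Starting material missing from the south plateau, per reagent charged, is 0.767; the last, still rising readings at 65 °C give 0.660 and 0.744. The turnover count N is the constant at the flask's temperature times the time in the flask, here for noon: 0.106.

target = (1 − toll · c(reagent)/c(starting material)) · (1 − exp(−N))

Noon will still be working at 2.0 h, with a reckoned 5.43% of target. Spring, with N = 0.349, will hold 18.2%. Dusk, with N = 12.4, will have finished at 38.7%, and midnight, with N = 134, at 80.8%. For summer the toll sum gives −15.0%, so it gets no number. Add no reagent to any flask: in the formula above, a larger c(reagent) means a larger toll.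

The forecast gives midnight > spring > noon > dusk > summer, with 80% first and 18% last, holding that “Temperature appears to affect mainly speed”.

The flasks give midnight > dusk > summer > spring > noon: midnight 82.9%, dusk 55.2%, summer 35.5%, spring 22.0%, noon 6.74%.

    starting material + reagent → intermediate B (k = 0.0320 L mol⁻¹ s⁻¹, Ea = 68.0 kJ mol⁻¹)
    starting material + reagent → intermediate A (k = 0.0380 L mol⁻¹ s⁻¹, Ea = 69.0 kJ mol⁻¹)
    intermediate B ⇌ intermediate A (K = 1.00, k = 0.00400 s⁻¹, Ea = 97.0 kJ mol⁻¹, ΔH = −29.0 kJ mol⁻¹)
    reagent + intermediate B → side product (k = 0.130 L mol⁻¹ s⁻¹, Ea = 73.0 kJ mol⁻¹)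
    starting material → target (k = 0.00190 s⁻¹, Ea = 115 kJ mol⁻¹)
    crystals ⇌ target, rate k6*(cs6 - [target]) while solid is left; crystals form when [target] > cs6 (solubility = 2.40 mM, k = 0.130 s⁻¹)
    (constants at 90 °C)

Part of what noon lacks at 6.74% is the hour of the reading. Its count grows from 0.106 to 1.06 at 20.0 h, which reckons 35.3%, and noon then holds 35.6%. In midnight, 12 percentage points of the target comes with the shrinking supply of reagent: midnight holds 82.9%, and the same run with reagent held at its charge holds 70.8%.

The readings are calculated for substances that don't exist.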